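**Plan**

1. Carotenoid numbering is used: C1–C6 is the triol ring, C1'–C6' the carbocycle of the other half, and O/C5'/C6'/C7'/C8' its dihydrofuran ring. The retrosynthesis cuts C11=C12 and C11'=C12' (Wittig) to a C10 dialdehyde and two C15 phosphonium salts.
2. In the dihydrofuran half, C7'–C8' and O–C5' are cut together, back to a sulfonium ylide of the C10 ring unit and a C5 enal. In the triol half the cuts are C5–OH (epoxide opening), C6–C7 (Heck) and C9–C10 (vinyl addition).
3. Enabling feature: in the ring O/C5'/C6'/C7'/C8', C5' is tertiary and allylic through the exocyclic C6'=C7' bond, so this ring is the ring-expanded isomer of a C7'–C8' vinyl oxirane on the C5'=C6' cyclohexene. Acid opens the oxirane at C7' to the allyl cation C5'–C6'–C7', the oxygen on C8' recloses on C5', and the ester on C10' keeps C8'–O from ionising.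
4. Forward: one enol triflate from silylated (4R,6R)-actinol serves both halves. Hydroxymethylation, bromide, chiral sulfonium salt and the one-flask ylide addition/ring expansion give the dihydrofuran C15 ester and then its phosphonium salt. Heck reaction, hydroxyl-directed syn epoxidation, anti hydrolysis at C5, vinyl addition and PPh3·HBr give the triol C15 salt.
5. The chain is joined last: triol salt plus C10 dialdehyde gives the C25 aldehyde, the dihydrofuran salt then gives C40, and desilylation gives the target.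
6. Stereochemistry: C3 and C3' come from actinol; C8' from the C2-symmetric sulfide; C5' from axial closure anti to the C3' silyloxy group; C5 and C6 from OH-directed epoxidation followed by inversion at C5. The E-alkenes come from the enal, the Heck step, thermodynamic salt formation and Wittig reactions with thermal equilibration.

Key step: step 7

Remark: (2R,5R)-2,5-dimethylthiolane is assumed to steer this allylic ylide in the sense known for its benzylic ylides, i.e. to the S-configured aldehyde-derived oxirane carbon.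
Remark: (4R,6R)-actinol 1 and the cyclic sulfate 7 are taken as catalogue compounds.

**Route**

Step 1
Reactants: 1 (4R,6R)-4-hydroxy-2,2,6-trimethylcyclohexan-1-one
Product: 2 (4R,6R)-4-[(tert-butyldimethylsilyl)oxy]-2,2,6-trimethylcyclohexan-1-one
Conditions: t-BuMe2SiCl, imidazole, DMF, rt
Reagents that add atoms: tert-butyldimethylsilyl chloride, CC(C)(C)[Si](C)(C)Cl
Why: Silyl ether formation at the only hydroxyl should proceed cleanly and touches no stereocentre.

Step 2
Reactants: 2 silyl ether of actinol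
Product: 4 (4R)-4-[(tert-butyldimethylsilyl)oxy]-2,6,6-trimethylcyclohex-1-en-1-yl trifluoromethanesulfonate, via potassium enolate 3 (not isolated)
Conditions: KN(SiMe3)2, THF, −78 °C; then PhNTf2, −78 °C → rt
Reagents that add atoms: N-phenylbis(trifluoromethanesulfonimide), O=S(=O)(N(c1ccccc1)S(=O)(=O)C(F)(F)F)C(F)(F)F
Why: Enol triflate formation can only go toward the methyl-bearing carbon because the other α-carbon is quaternary, so the C5 centre is erased and C3 is kept.

Step 3
Reactants: 4 enol triflate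
Product: 5 {(4R)-4-[(tert-butyldimethylsilyl)oxy]-2,6,6-trimethylcyclohex-1-en-1-yl}methanol
Conditions: Bu3SnCH2OH, Pd(PPh3)4 (5 mol %), LiCl, 1,4-dioxane, 100 °C
Reagents that add atoms: (tributylstannyl)methanol, CCCC[Sn](CCCC)(CCCC)CO
Why: Stille coupling of the enol triflate with the hydroxymethyl stannane should install C7' as CH2OH with the ring alkene kept in place.

Step 4
Reactants: 5 allylic alcohol
Product: 6 (4R)-1-(bromomethyl)-4-[(tert-butyldimethylsilyl)oxy]-2,6,6-trimethylcyclohex-1-ene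
Conditions: CBr4, PPh3, CH2Cl2, 0 °C
Reagents that add atoms: carbon tetrabromide, BrC(Br)(Br)Br
Why: Appel bromination of the primary allylic alcohol is neutral and should leave the silyl ether and the tetrasubstituted alkene untouched.

Step 5
Reactants: 7 (4S,7S)-4,7-dimethyl-1,3,2-dioxathiepane 2,2-dioxide
Product: 8 (2R,5R)-2,5-dimethylthiolane
Conditions: Na2S·9H2O, EtOH/H2O, 60 °C
Reagents that add atoms: sodium sulfide, [Na+].[Na+].[S-2]
Why: Double SN2 displacement of the cyclic sulfate by sulfide (second displacement 5-exo-tet) should invert both carbinol carbons, (S,S) to (R,R).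

Step 6
Reactants: 6 allylic bromide, 8 (2R,5R)-2,5-dimethylthiolane
Product: 9 (2R,5R)-1-({(4R)-4-[(tert-butyldimethylsilyl)oxy]-2,6,6-trimethylcyclohex-1-en-1-yl}methyl)-2,5-dimethylthiolan-1-ium tetrafluoroborate
Conditions: NaBF4, acetone, rt, dark
Reagents that add atoms: sodium tetrafluoroborate, [Na+].F[B-](F)(F)F
Why: SN2 S-alkylation by the primary allylic bromide (sulfonium salt formation) is driven by precipitation of NaBr, and the C2 symmetry of the sulfide means that sulfur is not a new stereocentre.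

Step 7
Reactants: 9 sulfonium tetrafluoroborate, 10 ethyl (2E)-3-methyl-4-oxobut-2-enoate
Product: 13 ethyl (2E)-3-{(2R,6S,7aR)-6-[(tert-butyldimethylsilyl)oxy]-4,4,7a-trimethyl-2,4,5,6,7,7a-hexahydro-1-benzofuran-2-yl}but-2-enoate, via sulfonium ylide 11 (not isolated), via trans-vinyl oxirane 12 (not isolated)
Conditions: t-BuOK, THF, −78 °C; 10, −78 → −30 °C; then camphorsulfonic acid (20 mol %), CH2Cl2, −30 → 0 °C
Reagents that add atoms: none
Why: The ylide 11 (carbanion at C7') adds to the aldehyde carbon of 10 to form C7'–C8' and the adduct closes by 3-exo-tet substitution at C7' to the trans-oxirane 12; the acid then opens the allylic C7'–O bond to the tertiary allyl cation C5'–C6'–C7', and the oxygen still bound to C8' closes on C5' (O–C5') in a cationic 5-endo closure on the far allyl terminus, the course also taken by cis-2-ene-1,4-diol cyclodehydrations. The closest known reaction types are the sulfur-ylide epoxidation of enals with allylic sulfonium salts of chiral thiolanes and the acid- or copper-catalysed ring expansion of vinyl oxiranes to 2,5-dihydrofurans, of which the 5,6-epoxide to 5,8-epoxide change of carotenoids is the mirror case. C8' is controlled by the (2R,5R)-thiolane, which shields one face of the ylide and should give the S-configured aldehyde carbon in 12; this centre is not touched in the ring expansion and is 8'R in 13 only because the CIP priorities change. C5' is set in the closure, which should take place axially on the cyclohexenyl cation, anti to the pseudo-equatorial silyloxy group at C3', as in peracid attack on 3-oxygenated β-end groups. The step needs 1,2- over 1,4-addition (semi-stabilised ylide, unhindered aldehyde), ionisation at C7'–O and not at C8'–O (the ester on C10' destabilises a C8' cation), and the cisoid cation, which the C1' gem-dimethyl group should enforce by pushing C8' to the C5' side. The acid is catalytic and cold so that the closure stays under kinetic control.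

Step 8
Reactants: 13 dihydrofuran C15 ester
Product: 14 (2E)-3-{(2R,6S,7aR)-6-[(tert-butyldimethylsilyl)oxy]-4,4,7a-trimethyl-2,4,5,6,7,7a-hexahydro-1-benzofuran-2-yl}but-2-en-1-ol
Conditions: i-Bu2AlH, CH2Cl2, −78 °C; aq. potassium sodium tartrate
Reagents that add atoms: none
Why: Hydride reduction of the conjugated ester to the allylic alcohol at low temperature should spare the allylic ether and the silyl ether, and the neutral work-up avoids ionisation at C8'.

Step 9
Reactants: 14 allylic alcohol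
Product: 16 [(2E)-3-{(2R,6S,7aR)-6-[(tert-butyldimethylsilyl)oxy]-4,4,7a-trimethyl-2,4,5,6,7,7a-hexahydro-1-benzofuran-2-yl}but-2-en-1-yl]triphenylphosphonium bromide, via allylic bromide 15 (not isolated)
Conditions: CBr4, PPh3, CH2Cl2, −20 °C; then PPh3, rt
Reagents that add atoms: carbon tetrabromide, BrC(Br)(Br)Br; triphenylphosphine, c1ccc(cc1)P(c1ccccc1)c1ccccc1
Why: Appel bromination followed by SN2 quaternisation of PPh3 at the primary allylic carbon gives the Wittig salt without acid, so the C8'–O bond and the E-alkene should be kept.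

Step 10
Reactants: 4 enol triflate, 17 but-3-en-2-one
Product: 18 (3E)-4-{(4R)-4-[(tert-butyldimethylsilyl)oxy]-2,6,6-trimethylcyclohex-1-en-1-yl}but-3-en-2-one
Conditions: Pd(OAc)2 (5 mol %), PPh3 (10 mol %), Et3N, DMF, 70 °C
Reagents that add atoms: none
Why: The Heck reaction of the enol triflate with the enone forms C6–C7, and syn insertion followed by syn β-hydride elimination should give the E-alkene.

Step 11
Reactants: 18 silyloxy dienone
Product: 19 (3E)-4-[(4R)-4-hydroxy-2,6,6-trimethylcyclohex-1-en-1-yl]but-3-en-2-one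
Conditions: Bu4NF, THF, 0 °C → rt
Reagents that add atoms: none
Why: Fluoride-mediated desilylation frees the homoallylic hydroxyl that has to direct the next step.

Step 12
Reactants: 19 hydroxy dienone
Product: 20 (3E)-4-[(1R,4S,6S)-4-hydroxy-2,2,6-trimethyl-7-oxabicyclo[4.1.0]heptan-1-yl]but-3-en-2-one
Conditions: VO(acac)2 (5 mol %), t-BuOOH, CH2Cl2, rt
Reagents that add atoms: tert-butyl hydroperoxide, CC(C)(C)OO
Why: Hydroxyl-directed epoxidation should deliver oxygen to the electron-rich C5=C6 bond from the face of the C3 hydroxyl (oxirane syn to OH, setting C5 and C6), while the electron-poor enone alkene stays inert.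

Step 13
Reactants: 20 syn-epoxy enone
Product: 21 (3E)-4-[(1R,2R,4S)-1,2,4-trihydroxy-2,6,6-trimethylcyclohexyl]but-3-en-2-one
Conditions: HClO4 (5 mol %), THF/H2O, 0 °C → rt
Reagents that add atoms: water, O
Why: Acid-catalysed anti opening of the epoxide by water should occur at C5 because a cation at C6 is destabilised by the enone, so C5 is inverted, the C6–O bond is kept and the trans-5,6-diol of the (3S,5R,6R) end group results.

Step 14
Reactants: 21 triol enone
Product: 22 (1R,2R,4S)-1-[(1E)-3-hydroxy-3-methylpenta-1,4-dien-1-yl]-2,6,6-trimethylcyclohexane-1,2,4-triol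
Conditions: CH2=CHMgBr (6 equiv), THF, −20 → 0 °C; aq. NH4Cl
Reagents that add atoms: vinylmagnesium bromide, C=C[Mg]Br
Why: Grignard 1,2-addition to the enone carbonyl follows deprotonation of the three hydroxyls, and the new carbinol centre (both epimers) is erased in the next step.

Step 15
Reactants: 22 vinyl carbinol
Product: 23 {(2E,4E)-3-methyl-5-[(1R,2R,4S)-1,2,4-trihydroxy-2,6,6-trimethylcyclohexyl]penta-2,4-dien-1-yl}triphenylphosphonium bromide
Conditions: PPh3·HBr, MeOH, 0 °C → rt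
Reagents that add atoms: triphenylphosphine hydrobromide, [Br-].c1ccc(cc1)[PH+](c1ccccc1)c1ccccc1
Why: Ionisation of the doubly allylic tertiary alcohol and capture of the pentadienyl cation by PPh3 at its primary terminus (allylic transposition to the phosphonium salt) should give the thermodynamically favoured 9E diene.

Step 16
Reactants: 23 triol phosphonium bromide, 24 (2E,4E,6E)-2,7-dimethylocta-2,4,6-trienedial
Product: 26 (2E,4E,6E,8E,10E,12E)-2,7,11-trimethyl-13-[(1R,2R,4S)-1,2,4-trihydroxy-2,6,6-trimethylcyclohexyl]trideca-2,4,6,8,10,12-hexaenal, via phosphonium ylide 25 (not isolated)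
Conditions: NaOMe, MeOH/CH2Cl2, 0 °C → rt, 24 in threefold excess; then EtOAc, reflux, dark
Reagents that add atoms: none
Why: The Wittig reaction of the semi-stabilised ylide with one aldehyde group of the excess dialdehyde forms C11=C12 in the presence of free hydroxyls, and heating should equilibrate any 11Z isomer to the all-E hexaenal.

Step 17
Reactants: 26 C25 aldehyde, 16 dihydrofuran phosphonium bromide
Product: 28 3'-O-(tert-butyldimethylsilyl) ether of the target, via phosphonium ylide 27 (not isolated)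
Conditions: NaOMe, MeOH/CH2Cl2, 0 °C → rt, dark; then EtOAc, 60 °C
Reagents that add atoms: none
Why: The second Wittig reaction forms C11'=C12' under mild alkoxide conditions that leave the C8'–O bond alone, and gentle heating should equilibrate residual Z isomer to the all-E polyene.

Step 18
Reactants: 28 silyl ether of the target
Product: 29 (3S,5R,6R,3'S,5'R,8'R)-5',8'-epoxy-5,6,5',8'-tetrahydro-β,β-carotene-3,5,6,3'-tetrol
Conditions: Bu4NF, THF, 0 °C → rt, dark
Reagents that add atoms: none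
Why: Fluoride-mediated desilylation is non-acidic and should spare the doubly allylic C8'–O bond, the tertiary alcohols and the polyene.

**Compound list**

1 | (4R,6R)-4-hydroxy-2,2,6-trimethylcyclohexan-1-one ((4R,6R)-actinol) | C[C@H]1C(=O)C(C)(C)C[C@H](O)C1 | starting material
2 | (4R,6R)-4-[(tert-butyldimethylsilyl)oxy]-2,2,6-trimethylcyclohexan-1-one | C[C@H]1C(=O)C(C)(C)C[C@H](O[Si](C)(C)C(C)(C)C)C1 | intermediate
3 | potassium (4R)-4-[(tert-butyldimethylsilyl)oxy]-2,6,6-trimethylcyclohex-1-en-1-olate | CC1=C([O-])C(C)(C)C[C@H](O[Si](C)(C)C(C)(C)C)C1.[K+] | intermediate (not isolated)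
4 | (4R)-4-[(tert-butyldimethylsilyl)oxy]-2,6,6-trimethylcyclohex-1-en-1-yl trifluoromethanesulfonate | CC1=C(OS(=O)(=O)C(F)(F)F)C(C)(C)C[C@H](O[Si](C)(C)C(C)(C)C)C1 | intermediate
5 | {(4R)-4-[(tert-butyldimethylsilyl)oxy]-2,6,6-trimethylcyclohex-1-en-1-yl}methanol | CC1=C(CO)C(C)(C)C[C@H](O[Si](C)(C)C(C)(C)C)C1 | intermediate
6 | (4R)-1-(bromomethyl)-4-[(tert-butyldimethylsilyl)oxy]-2,6,6-trimethylcyclohex-1-ene | CC1=C(CBr)C(C)(C)C[C@H](O[Si](C)(C)C(C)(C)C)C1 | intermediate
7 | (4S,7S)-4,7-dimethyl-1,3,2-dioxathiepane 2,2-dioxide (cyclic sulfate of (2S,5S)-hexane-2,5-diol) | C[C@H]1CC[C@H](C)OS(=O)(=O)O1 | starting material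
8 | (2R,5R)-2,5-dimethylthiolane | C[C@@H]1CC[C@@H](C)S1 | intermediate
9 | (2R,5R)-1-({(4R)-4-[(tert-butyldimethylsilyl)oxy]-2,6,6-trimethylcyclohex-1-en-1-yl}methyl)-2,5-dimethylthiolan-1-ium tetrafluoroborate | CC1=C(C[S+]2[C@H](C)CC[C@H]2C)C(C)(C)C[C@H](O[Si](C)(C)C(C)(C)C)C1.F[B-](F)(F)F | intermediate
10 | ethyl (2E)-3-methyl-4-oxobut-2-enoate | CCOC(=O)/C=C(\C)C=O | starting material
11 | sulfonium ylide of 9 (carbanion at the exocyclic carbon C7') | CC1=C([CH-][S+]2[C@H](C)CC[C@H]2C)C(C)(C)C[C@H](O[Si](C)(C)C(C)(C)C)C1 | intermediate (not isolated)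
12 | ethyl (2E)-3-[(2S,3S)-3-{(4R)-4-[(tert-butyldimethylsilyl)oxy]-2,6,6-trimethylcyclohex-1-en-1-yl}oxiran-2-yl]but-2-enoate | CCOC(=O)/C=C(\C)[C@@H]1O[C@H]1C2=C(C)C[C@@H](O[Si](C)(C)C(C)(C)C)CC2(C)C | intermediate (not isolated)
13 | ethyl (2E)-3-{(2R,6S,7aR)-6-[(tert-butyldimethylsilyl)oxy]-4,4,7a-trimethyl-2,4,5,6,7,7a-hexahydro-1-benzofuran-2-yl}but-2-enoate | CCOC(=O)/C=C(\C)[C@H]1C=C2C(C)(C)C[C@H](O[Si](C)(C)C(C)(C)C)C[C@@]2(C)O1 | intermediate
14 | (2E)-3-{(2R,6S,7aR)-6-[(tert-butyldimethylsilyl)oxy]-4,4,7a-trimethyl-2,4,5,6,7,7a-hexahydro-1-benzofuran-2-yl}but-2-en-1-ol | OC/C=C(\C)[C@H]1C=C2C(C)(C)C[C@H](O[Si](C)(C)C(C)(C)C)C[C@@]2(C)O1 | intermediate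
15 | (2R,6S,7aR)-2-[(2E)-4-bromobut-2-en-2-yl]-6-[(tert-butyldimethylsilyl)oxy]-4,4,7a-trimethyl-2,4,5,6,7,7a-hexahydro-1-benzofuran | BrC/C=C(\C)[C@H]1C=C2C(C)(C)C[C@H](O[Si](C)(C)C(C)(C)C)C[C@@]2(C)O1 | intermediate (not isolated)
16 | [(2E)-3-{(2R,6S,7aR)-6-[(tert-butyldimethylsilyl)oxy]-4,4,7a-trimethyl-2,4,5,6,7,7a-hexahydro-1-benzofuran-2-yl}but-2-en-1-yl]triphenylphosphonium bromide | [Br-].c1ccc(cc1)[P+](c1ccccc1)(c1ccccc1)C/C=C(\C)[C@H]1C=C2C(C)(C)C[C@H](O[Si](C)(C)C(C)(C)C)C[C@@]2(C)O1 | intermediate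
17 | but-3-en-2-one | CC(=O)C=C | starting material
18 | (3E)-4-{(4R)-4-[(tert-butyldimethylsilyl)oxy]-2,6,6-trimethylcyclohex-1-en-1-yl}but-3-en-2-one | CC(=O)/C=C/C1=C(C)C[C@@H](O[Si](C)(C)C(C)(C)C)CC1(C)C | intermediate
19 | (3E)-4-[(4R)-4-hydroxy-2,6,6-trimethylcyclohex-1-en-1-yl]but-3-en-2-one | CC(=O)/C=C/C1=C(C)C[C@@H](O)CC1(C)C | intermediate
20 | (3E)-4-[(1R,4S,6S)-4-hydroxy-2,2,6-trimethyl-7-oxabicyclo[4.1.0]heptan-1-yl]but-3-en-2-one (oxirane syn to the hydroxyl) | CC(=O)/C=C/[C@]12O[C@@]1(C)C[C@@H](O)CC2(C)C | intermediate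
21 | (3E)-4-[(1R,2R,4S)-1,2,4-trihydroxy-2,6,6-trimethylcyclohexyl]but-3-en-2-one | CC(=O)/C=C/[C@@]1(O)C(C)(C)C[C@H](O)C[C@@]1(C)O | intermediate
22 | (1R,2R,4S)-1-[(1E)-3-hydroxy-3-methylpenta-1,4-dien-1-yl]-2,6,6-trimethylcyclohexane-1,2,4-triol (both epimers at the side-chain carbinol carbon) | C=CC(C)(O)/C=C/[C@@]1(O)C(C)(C)C[C@H](O)C[C@@]1(C)O | intermediate
23 | {(2E,4E)-3-methyl-5-[(1R,2R,4S)-1,2,4-trihydroxy-2,6,6-trimethylcyclohexyl]penta-2,4-dien-1-yl}triphenylphosphonium bromide | [Br-].c1ccc(cc1)[P+](c1ccccc1)(c1ccccc1)C/C=C(C)/C=C/[C@@]1(O)C(C)(C)C[C@H](O)C[C@@]1(C)O | intermediate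
24 | (2E,4E,6E)-2,7-dimethylocta-2,4,6-trienedial | O=C/C(C)=C/C=C/C=C(C)/C=O | starting material
25 | phosphonium ylide of 23 | c1ccc(cc1)[P+](c1ccccc1)(c1ccccc1)[CH-]/C=C(C)/C=C/[C@@]1(O)C(C)(C)C[C@H](O)C[C@@]1(C)O | intermediate (not isolated)
26 | (2E,4E,6E,8E,10E,12E)-2,7,11-trimethyl-13-[(1R,2R,4S)-1,2,4-trihydroxy-2,6,6-trimethylcyclohexyl]trideca-2,4,6,8,10,12-hexaenal | CC(/C=C/C=C(C)/C=C/[C@@]1(O)C(C)(C)C[C@H](O)C[C@@]1(C)O)=C\C=C\C=C(C)\C=O | intermediate
27 | phosphonium ylide of 16 | c1ccc(cc1)[P+](c1ccccc1)(c1ccccc1)[CH-]/C=C(\C)[C@H]1C=C2C(C)(C)C[C@H](O[Si](C)(C)C(C)(C)C)C[C@@]2(C)O1 | intermediate (not isolated)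
28 | 3'-O-(tert-butyldimethylsilyl) ether of (3S,5R,6R,3'S,5'R,8'R)-5',8'-epoxy-5,6,5',8'-tetrahydro-β,β-carotene-3,5,6,3'-tetrol | CC(/C=C/C=C(C)/C=C/[C@@]1(O)C(C)(C)C[C@H](O)C[C@@]1(C)O)=C\C=C\C=C(C)\C=C\C=C(/C)[C@H]1C=C2C(C)(C)C[C@H](O[Si](C)(C)C(C)(C)C)C[C@@]2(C)O1 | intermediate
29 | (3S,5R,6R,3'S,5'R,8'R)-5',8'-epoxy-5,6,5',8'-tetrahydro-β,β-carotene-3,5,6,3'-tetrol (CNP0210286.2) | CC(/C=C/C=C(C)/C=C/[C@@]1(O)C(C)(C)C[C@H](O)C[C@@]1(C)O)=C\C=C\C=C(C)\C=C\C=C(/C)[C@H]1C=C2C(C)(C)C[C@H](O)C[C@@]2(C)O1 | target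

**Count and risks**

Total step count: 18. Longest linear sequence: 11 steps (steps 1, 2 and 10 to 18).

Steps most likely to fail:

Step 7. The facial selectivity may be poor, either in the addition of the hindered ylide to the aldehyde (C8') or in the cationic closure (C5'). The ylide may add in conjugate fashion to the enoate, or the acid may reopen the dihydrofuran so that kinetic control is lost. The fallback sets out from 5 and comes back at 13. Sharpless asymmetric epoxidation of 5 (Ti(OiPr)4, D-(−)-diethyl tartrate, t-BuOOH) would give the epoxy alcohol with the oxirane anti to the silyloxy group, {(1R,4S,6R)-4-[(tert-butyldimethylsilyl)oxy]-2,2,6-trimethyl-7-oxabicyclo[4.1.0]heptan-1-yl}methanol F1. Dess–Martin oxidation would give (1S,4S,6R)-4-[(tert-butyldimethylsilyl)oxy]-2,2,6-trimethyl-7-oxabicyclo[4.1.0]heptane-1-carbaldehyde F2. Horner–Wadsworth–Emmons reaction with triethyl (2E)-3-methyl-4-phosphonobut-2-enoate and NaH would give ethyl (2E,4E)-3-methyl-5-{(1S,4S,6R)-4-[(tert-butyldimethylsilyl)oxy]-2,2,6-trimethyl-7-oxabicyclo[4.1.0]heptan-1-yl}penta-2,4-dienoate F3. Catalytic camphorsulfonic acid in CH2Cl2 would then bring about the 5,6-epoxide to 5,8-epoxide rearrangement, in which the oxygen stays on C5' (configuration from the reagent-controlled epoxidation) and closes on C8'. This would give 13 together with its C8' epimer, ethyl (2E)-3-{(2S,6S,7aR)-6-[(tert-butyldimethylsilyl)oxy]-4,4,7a-trimethyl-2,4,5,6,7,7a-hexahydro-1-benzofuran-2-yl}but-2-enoate F4, which is removed by chromatography.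

Step 13. Water may attack C6 instead of C5, the anti course may be lost through a free cation, or a pinacol-type ring contraction may take over. The fallback sets out from 5 and comes back at 21. Sharpless asymmetric epoxidation of 5 with L-(+)-diethyl tartrate would put the oxirane syn to the silyloxy group, {(1S,4S,6S)-4-[(tert-butyldimethylsilyl)oxy]-2,2,6-trimethyl-7-oxabicyclo[4.1.0]heptan-1-yl}methanol F5. Opening with benzoic acid and Ti(OiPr)4, which delivers the nucleophile to the oxirane carbon remote from the carbinol (C5) with inversion, would give (1R,2S,5S)-5-[(tert-butyldimethylsilyl)oxy]-2-hydroxy-2-(hydroxymethyl)-1,3,3-trimethylcyclohexyl benzoate F6. Oxidation of the primary alcohol (TEMPO, PhI(OAc)2) would give (1R,2R,5S)-5-[(tert-butyldimethylsilyl)oxy]-2-formyl-2-hydroxy-1,3,3-trimethylcyclohexyl benzoate F7. Wittig reaction with 1-(triphenylphosphoranylidene)propan-2-one would give (1R,2R,5S)-5-[(tert-butyldimethylsilyl)oxy]-2-hydroxy-1,3,3-trimethyl-2-[(1E)-3-oxobut-1-en-1-yl]cyclohexyl benzoate F8. Methanolysis of the benzoate (K2CO3, MeOH) would give (3E)-4-{(1R,2R,4S)-4-[(tert-butyldimethylsilyl)oxy]-1,2-dihydroxy-2,6,6-trimethylcyclohexyl}but-3-en-2-one F9, and Bu4NF would then give 21.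

Step 15. The pentadienyl cation may be captured by the tertiary hydroxyl at C6 (spiro ether) or may undergo a 1,2-shift instead of capture by PPh3, and 9E control may be lost. The fallback sets out from 21 and comes back at 26. Horner–Wadsworth–Emmons reaction of 21 with triethyl phosphonoacetate and excess NaH would give ethyl (2E,4E)-3-methyl-5-[(1R,2R,4S)-1,2,4-trihydroxy-2,6,6-trimethylcyclohexyl]penta-2,4-dienoate F10, freed of its 2Z isomer by chromatography. Reduction with i-Bu2AlH would give (1R,2R,4S)-1-[(1E,3E)-5-hydroxy-3-methylpenta-1,3-dien-1-yl]-2,6,6-trimethylcyclohexane-1,2,4-triol F11. Corey–Kim chlorination (N-chlorosuccinimide, Me2S), which is selective for the allylic hydroxyl, would give (1R,2R,4S)-1-[(1E,3E)-5-chloro-3-methylpenta-1,3-dien-1-yl]-2,6,6-trimethylcyclohexane-1,2,4-triol F12. PPh3 would then give {(2E,4E)-3-methyl-5-[(1R,2R,4S)-1,2,4-trihydroxy-2,6,6-trimethylcyclohexyl]penta-2,4-dien-1-yl}triphenylphosphonium chloride F13, which would take the place of 23 under the conditions of step 16 and give 26.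

Further compounds
F1 | step 7 | {(1R,4S,6R)-4-[(tert-butyldimethylsilyl)oxy]-2,2,6-trimethyl-7-oxabicyclo[4.1.0]heptan-1-yl}methanol | OC[C@@]12O[C@]1(C)C[C@@H](O[Si](C)(C)C(C)(C)C)CC2(C)C
F2 | step 7 | (1S,4S,6R)-4-[(tert-butyldimethylsilyl)oxy]-2,2,6-trimethyl-7-oxabicyclo[4.1.0]heptane-1-carbaldehyde | O=C[C@@]12O[C@]1(C)C[C@@H](O[Si](C)(C)C(C)(C)C)CC2(C)C
F3 | step 7 | ethyl (2E,4E)-3-methyl-5-{(1S,4S,6R)-4-[(tert-butyldimethylsilyl)oxy]-2,2,6-trimethyl-7-oxabicyclo[4.1.0]heptan-1-yl}penta-2,4-dienoate | CCOC(=O)/C=C(C)/C=C/[C@@]12O[C@]1(C)C[C@@H](O[Si](C)(C)C(C)(C)C)CC2(C)C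
F4 | step 7 | ethyl (2E)-3-{(2S,6S,7aR)-6-[(tert-butyldimethylsilyl)oxy]-4,4,7a-trimethyl-2,4,5,6,7,7a-hexahydro-1-benzofuran-2-yl}but-2-enoate | CCOC(=O)/C=C(\C)[C@@H]1C=C2C(C)(C)C[C@H](O[Si](C)(C)C(C)(C)C)C[C@@]2(C)O1
F5 | step 13 | {(1S,4S,6S)-4-[(tert-butyldimethylsilyl)oxy]-2,2,6-trimethyl-7-oxabicyclo[4.1.0]heptan-1-yl}methanol | OC[C@]12O[C@@]1(C)C[C@@H](O[Si](C)(C)C(C)(C)C)CC2(C)C
F6 | step 13 | (1R,2S,5S)-5-[(tert-butyldimethylsilyl)oxy]-2-hydroxy-2-(hydroxymethyl)-1,3,3-trimethylcyclohexyl benzoate | OC[C@@]1(O)C(C)(C)C[C@H](O[Si](C)(C)C(C)(C)C)C[C@@]1(C)OC(=O)c1ccccc1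
F7 | step 13 | (1R,2R,5S)-5-[(tert-butyldimethylsilyl)oxy]-2-formyl-2-hydroxy-1,3,3-trimethylcyclohexyl benzoate | O=C[C@@]1(O)C(C)(C)C[C@H](O[Si](C)(C)C(C)(C)C)C[C@@]1(C)OC(=O)c1ccccc1
F8 | step 13 | (1R,2R,5S)-5-[(tert-butyldimethylsilyl)oxy]-2-hydroxy-1,3,3-trimethyl-2-[(1E)-3-oxobut-1-en-1-yl]cyclohexyl benzoate | CC(=O)/C=C/[C@@]1(O)C(C)(C)C[C@H](O[Si](C)(C)C(C)(C)C)C[C@@]1(C)OC(=O)c1ccccc1
F9 | step 13 | (3E)-4-{(1R,2R,4S)-4-[(tert-butyldimethylsilyl)oxy]-1,2-dihydroxy-2,6,6-trimethylcyclohexyl}but-3-en-2-one | CC(=O)/C=C/[C@@]1(O)C(C)(C)C[C@H](O[Si](C)(C)C(C)(C)C)C[C@@]1(C)O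
F10 | step 15 | ethyl (2E,4E)-3-methyl-5-[(1R,2R,4S)-1,2,4-trihydroxy-2,6,6-trimethylcyclohexyl]penta-2,4-dienoate | CCOC(=O)/C=C(C)/C=C/[C@@]1(O)C(C)(C)C[C@H](O)C[C@@]1(C)O
F11 | step 15 | (1R,2R,4S)-1-[(1E,3E)-5-hydroxy-3-methylpenta-1,3-dien-1-yl]-2,6,6-trimethylcyclohexane-1,2,4-triol | OC/C=C(C)/C=C/[C@@]1(O)C(C)(C)C[C@H](O)C[C@@]1(C)O
F12 | step 15 | (1R,2R,4S)-1-[(1E,3E)-5-chloro-3-methylpenta-1,3-dien-1-yl]-2,6,6-trimethylcyclohexane-1,2,4-triol | ClC/C=C(C)/C=C/[C@@]1(O)C(C)(C)C[C@H](O)C[C@@]1(C)O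
F13 | step 15 | {(2E,4E)-3-methyl-5-[(1R,2R,4S)-1,2,4-trihydroxy-2,6,6-trimethylcyclohexyl]penta-2,4-dien-1-yl}triphenylphosphonium chloride | [Cl-].c1ccc(cc1)[P+](c1ccccc1)(c1ccccc1)C/C=C(C)/C=C/[C@@]1(O)C(C)(C)C[C@H](O)C[C@@]1(C)O
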